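Which species holds most of the charge in the flask at 10 h, and how large is its share, given a charge of 1.1 M, less than in either earlier run?

| flask | starting material | remark | time |
|---|---|---|---|
| autumn | 1.5 M | run made earlier |  |
| dusk | 2.4 M | run made earlier |  |
| flask | 1.1 M |  | 10 h |

| run | time / h | intermediate B / % | product / % | intermediate A / % | starting material / % | intermediate C / % |
|---|---|---|---|---|---|---|
| autumn | 2.50 | 15.7 | 0 | 40.9 | 46.4 | 1.2 |
| autumn | 5.00 | 30.3 | 1.1 | 32.7 | 31.5 | 1.3 |
| autumn | 8.00 | 43.0 | 2.4 | 24.2 | 25.2 | 6.3 |
| autumn | 10.0 | 46.4 | 5.0 | 19.1 | 19.9 | 7.3 |
| dusk | 2.50 | 14.4 | 1.1 | 39.4 | 46.2 | 0 |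
| dusk | 5.00 | 29.8 | 0.9 | 34.0 | 32.3 | 4.7 |
| dusk | 8.00 | 42.0 | 2.6 | 24.2 | 24.9 | 6.1 |
| dusk | 10.0 | 47.2 | 4.2 | 19.3 | 19.2 | 8.5 |

(each reading ± 1 percentage point)

- the largest share of what was charged as starting material, at 10 h belongs to (intermediate C / product / intermediate A / intermediate B / starting material)
- the largest share itself, whichever of these holds it, in percent of the starting material charged

- the numbers in the tables scatter by 1 percentage point (one standard deviation)
- a reading or a percentage of product counts all its forms, free or not

Two chemists argue this, and both carry the percentages over to the flask unchanged, since the runs at 1.5 M and 2.4 M agree within the scatter. The first counts P, the share that is no longer starting material or intermediate A, which averages 61.2% at 10.0 h, and for the sake of a simple view gives all of P to intermediate B, setting aside the 12.5% that intermediate C and product together read on average at that time.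

The second keeps P but treats what has moved beyond intermediate B as a correction, using the leak per hour λ, the part of P standing as intermediate C or product divided by the time, which the 10.0 h readings put at 0.0211 h⁻¹, and the 8.00 h readings at 0.0212 h⁻¹. Intermediate B at time t is then P(1 − λt), and I commit to that reckoning: 48.3% in the flask, more than the starting material or intermediate A read.

The forecast, a little below my figure, names intermediate B at 46.8%: “B holds the largest share”.

The flask gives intermediate B at 48.2%, which is 13 percentage points below the first chemist's P.

    crystals ⇌ product, rate k1*(cs1 - [product]) while solid is left; crystals form when [product] > cs1 (solubility = 0.450 M, k = 7.30 h⁻¹)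
    intermediate C → product (k = 0.120 h⁻¹)
    intermediate B ⇌ intermediate C (K = 1.60, k = 0.0470 h⁻¹)
    intermediate A → intermediate B (k = 0.200 h⁻¹)
    starting material ⇌ intermediate A (K = 1.30, k = 0.530 h⁻¹)

At 10.0 h the flask still makes intermediate B 2.02 times faster than it uses it up, each step taken net. Its own leak per hour stands at 0.0199 h⁻¹ beside the 0.0211 h⁻¹ read from the runs. The same flask read at 2.5 h has P = 14.9%, and λ takes 5.27% of that away, leaving 14.1% against the simulated 14.2%; at so early a reading the first chemist's view serves, with starting material ahead of both at 45.4%.

The numbers in the tables are calculated with made-up constants; noise was put on by code.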